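Ring B is cut across C5–C6 and C9–C10 into dimethyl mesaconate and Danishefsky's diene. One enantioselective Diels–Alder reaction closes ring B and sets both stereocentres. It exploits the vicinal pair C10 (quaternary) and C5, where the C10 methyl is cis and the C1 chain trans to the C4 carbon on C5, exactly the E geometry of the dienophile, while the diene delivers C6, the C7 ketone and the C8=C9 enone. The precursor is simply the two commercial acyclic partners. Afterwards the C4 ester becomes isopropenyl, the C1 ester the propanoate chain, and aromatic ring C with its free C11/C14 hydroquinone is annulated onto C8=C9 with a sulfonyl tetronate.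

Key step: step 1

Remark: locants C1 to C14 are those of the target (C10 quaternary carbon, C5 its CH neighbour, C6 ring CH2, C7 ketone, C8/C9 ring-fusion carbons, C11 to C14 the remaining arene carbons, C4 the isopropenyl carbon, C1 to C3 the acid chain); butenolide locants are those of furan-2(5H)-one.

Assumption: the enantiomer of the catalyst is chosen so that it exposes the face of 1 that leads to (1R,6R)-5.

Step 1
Reactants: 1 dimethyl mesaconate [dimethyl (E)-2-methylbut-2-enedioate]; 2 Danishefsky's diene [(E)-1-methoxy-3-(trimethylsilyloxy)buta-1,3-diene]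
Product: 5 dimethyl (1R,6R)-1-methyl-4-oxocyclohex-2-ene-1,6-dicarboxylate, via silyl enol ether cycloadduct 3 (not isolated), via methoxy ketone 4 (not isolated)
Conditions: 1-(2-methylphenyl)-3,3-diphenyltetrahydro-1H,3H-pyrrolo[1,2-c][1,3,2]oxazaborole (10 mol%; the antipode that gives (1R,6R)-5), AlBr3 (8 mol%), CH2Cl2, −78 °C, slow addition of 2 (1.5 equiv); then 0.1 M HCl, THF, 0 °C
Reagents that add atoms: none
Why: The AlBr3-activated oxazaborolidine binds an ester carbonyl of 1 and lowers its LUMO, so that the electron-rich diene adds in a concerted but asynchronous [4+2] cycloaddition in which the CH2 terminus of 2 bonds first to the unsubstituted alkene carbon (future C5) and the methoxy-bearing terminus then bonds to the methylated carbon (future C10). The closest known reaction type is the oxazaborolidinium-catalysed Diels–Alder reaction of 2-silyloxy and 1-alkoxy-3-silyloxy butadienes with fumarate and methacrylate-type esters. Ring B is the only ring closed, and it is closed by the cycloaddition itself as an all-carbon six-membered ring. The relative configuration of C5 and C10 is controlled by the E geometry of 1, which suprafacial addition transfers as C10 methyl cis to the C5 ester with the two esters trans, and the absolute configuration is controlled by the chiral Lewis acid, which leaves one face of the bound dienophile open. The step needs regioselectivity, secured by the push of the siloxy and methoxy groups toward the CH2 terminus and by the lower substitution and higher electrophilicity of C5, and it needs retention of the alkene geometry, secured by the concerted pathway at low temperature. Dilute acid then hydrolyses the silyl enol ether 3 and eliminates methanol from 4, which touches neither the quaternary C10 nor C5.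

Step 2
Reactants: 5 dimethyl (1R,6R)-1-methyl-4-oxocyclohex-2-ene-1,6-dicarboxylate
Product: 6 dimethyl (8R,9R)-8-methyl-1,4-dioxaspiro[4.5]dec-6-ene-8,9-dicarboxylate
Conditions: TMSOCH2CH2OTMS (1.5 equiv), TMSOTf (5 mol%), CH2Cl2, −78 → −20 °C; pyridine
Reagents that add atoms: 1,2-bis(trimethylsilyloxy)ethane, C[Si](C)(C)OCCO[Si](C)(C)C
Why: Silyl-transfer ketalisation masks the only ketone under nearly neutral conditions, and the C8=C9 bond cannot migrate because C10 is quaternary, so the alkene and both stereocentres stay in place.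

Step 3
Reactants: 6 dimethyl (8R,9R)-8-methyl-1,4-dioxaspiro[4.5]dec-6-ene-8,9-dicarboxylate
Product: 7 methyl (8R,9R)-9-[methoxy(methyl)carbamoyl]-8-methyl-1,4-dioxaspiro[4.5]dec-6-ene-8-carboxylate
Conditions: MeNH(OMe)·HCl (2 equiv), iPrMgCl (4 equiv), THF, −20 → 0 °C
Reagents that add atoms: N,O-dimethylhydroxylamine hydrochloride, CNOC.Cl
Why: Direct ester-to-Weinreb-amide exchange with the chloromagnesium amide takes place at the secondary C4 ester, whereas the C1 ester on the quaternary C10 is sterically shielded and should remain, and the weakly basic amide should not epimerise C5.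

Step 4
Reactants: 7 methyl (8R,9R)-9-[methoxy(methyl)carbamoyl]-8-methyl-1,4-dioxaspiro[4.5]dec-6-ene-8-carboxylate
Product: 8 methyl (8R,9R)-9-acetyl-8-methyl-1,4-dioxaspiro[4.5]dec-6-ene-8-carboxylate
Conditions: MeMgBr (1.5 equiv), THF, −20 → 0 °C; aq. NH4Cl
Reagents that add atoms: methylmagnesium bromide, C[Mg]Br
Why: Weinreb ketone synthesis, in which the magnesium chelate of the tetrahedral adduct holds until the quench, so only one methyl is delivered and no free alkoxide arises next to the hindered C1 ester, which is left unattacked at this temperature.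

Step 5
Reactants: 8 methyl (8R,9R)-9-acetyl-8-methyl-1,4-dioxaspiro[4.5]dec-6-ene-8-carboxylate
Product: 9 methyl (8R,9S)-8-methyl-9-(prop-1-en-2-yl)-1,4-dioxaspiro[4.5]dec-6-ene-8-carboxylate
Conditions: Ph3PCH3Br (2 equiv), KOtBu (1.9 equiv), THF, 0 → 25 °C
Reagents that add atoms: methyltriphenylphosphonium bromide, [Br-].C[P+](c1ccccc1)(c1ccccc1)c1ccccc1
Why: Wittig methylenation gives the isopropenyl group with no regiochemical ambiguity, and the lithium-free ylide should add to the methyl ketone faster than it removes the hindered C5–H, so the C5 configuration is retained (the descriptor changes only through priorities).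

Step 6
Reactants: 9 methyl (8R,9S)-8-methyl-9-(prop-1-en-2-yl)-1,4-dioxaspiro[4.5]dec-6-ene-8-carboxylate
Product: 10 [(8R,9S)-8-methyl-9-(prop-1-en-2-yl)-1,4-dioxaspiro[4.5]dec-6-en-8-yl]methanol
Conditions: LiAlH4 (1.5 equiv), THF, 0 → 25 °C
Reagents that add atoms: none
Why: Hydride reduction of the hindered ester to the neopentyl alcohol, to which the ketal, both alkenes and both stereocentres are inert.

Step 7
Reactants: 10 [(8R,9S)-8-methyl-9-(prop-1-en-2-yl)-1,4-dioxaspiro[4.5]dec-6-en-8-yl]methanol
Product: 11 (8R,9S)-8-methyl-9-(prop-1-en-2-yl)-1,4-dioxaspiro[4.5]dec-6-ene-8-carbaldehyde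
Conditions: Dess–Martin periodinane (1.3 equiv), NaHCO3, CH2Cl2, 0 → 25 °C
Reagents that add atoms: none
Why: Dess–Martin oxidation stops at the aldehyde, which has no alpha hydrogen and so can neither epimerise nor isomerise, while the bicarbonate buffer protects the ketal.

Step 8
Reactants: 11 (8R,9S)-8-methyl-9-(prop-1-en-2-yl)-1,4-dioxaspiro[4.5]dec-6-ene-8-carbaldehyde
Product: 12 methyl (2E)-3-[(8S,9S)-8-methyl-9-(prop-1-en-2-yl)-1,4-dioxaspiro[4.5]dec-6-en-8-yl]prop-2-enoate
Conditions: (MeO)2P(O)CH2CO2Me (1.5 equiv), NaH (1.4 equiv), THF, 0 → 40 °C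
Reagents that add atoms: trimethyl phosphonoacetate, COC(=O)CP(=O)(OC)OC
Why: Horner–Wadsworth–Emmons olefination with the small phosphonoacetate anion tolerates the neopentyl aldehyde and adds C2 and C3 as the E enoate (the C10 descriptor changes only through priorities).

Step 9
Reactants: 12 methyl (2E)-3-[(8S,9S)-8-methyl-9-(prop-1-en-2-yl)-1,4-dioxaspiro[4.5]dec-6-en-8-yl]prop-2-enoate
Product: 13 methyl 3-[(8R,9S)-8-methyl-9-(prop-1-en-2-yl)-1,4-dioxaspiro[4.5]dec-6-en-8-yl]propanoate
Conditions: Mg turnings (10 equiv), MeOH, 0 → 25 °C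
Reagents that add atoms: none
Why: Dissolving-metal conjugate reduction with magnesium in methanol reduces only the electron-poor enoate C=C through its radical anion, whereas the isopropenyl group, the ring alkene and the ketal are not reducible under these conditions.

Step 10
Reactants: 13 methyl 3-[(8R,9S)-8-methyl-9-(prop-1-en-2-yl)-1,4-dioxaspiro[4.5]dec-6-en-8-yl]propanoate
Product: 14 methyl 3-[(1R,6S)-1-methyl-4-oxo-6-(prop-1-en-2-yl)cyclohex-2-en-1-yl]propanoate
Conditions: 1 M HCl, THF, 25 °C
Reagents that add atoms: water, O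
Why: The allylic dioxolane hydrolyses readily through an allyl-stabilised oxocarbenium ion and returns the C7 enone, while the isopropenyl group and the methyl ester survive dilute acid at room temperature.

Step 11
Reactants: 15 4-methoxyfuran-2(5H)-one
Product: 16 3-bromo-4-methoxyfuran-2(5H)-one
Conditions: NBS (1.05 equiv), CH2Cl2, 25 °C, dark
Reagents that add atoms: N-bromosuccinimide, O=C1CCC(=O)N1Br
Why: Electrophilic bromination at C3, the nucleophilic alpha carbon of the vinylogous carbonate, by addition and loss of a proton.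

Step 12
Reactants: 16 3-bromo-4-methoxyfuran-2(5H)-one
Product: 17 4-methoxy-3-(propan-2-yl)furan-2(5H)-one
Conditions: iPrZnBr (1.5 equiv, THF), Pd(OAc)2 (2 mol%), 2-dicyclohexylphosphino-2′,6′-bis(dimethylamino)biphenyl (4 mol%), THF/toluene, 25 °C
Reagents that add atoms: isopropylzinc bromide, CC(C)[Zn]Br
Why: Negishi coupling of a secondary alkylzinc halide, in which the electron-poor alkenyl bromide adds readily to zerovalent palladium and the biaryl phosphine speeds reductive elimination over beta-hydride elimination, so the branched isopropyl group should be retained.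

Step 13
Reactants: 17 4-methoxy-3-(propan-2-yl)furan-2(5H)-one
Product: 18 4-methoxy-5-(phenylsulfanyl)-3-(propan-2-yl)furan-2(5H)-one (racemic)
Conditions: LiN(iPr)2 (1.05 equiv), THF, −78 °C; cannulated into PhSSPh (1.5 equiv), THF, −78 → −40 °C; aq. NH4Cl
Reagents that add atoms: diphenyl disulfide, c1ccc(cc1)SSc1ccccc1
Why: Deprotonation at C5 gives the aromatic lithium 2-furanolate, which is sulfenylated at C5 because C3 is blocked by the isopropyl group, and inverse addition into excess disulfide limits double sulfenylation.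

Step 14
Reactants: 18 4-methoxy-5-(phenylsulfanyl)-3-(propan-2-yl)furan-2(5H)-one
Product: 19 4-methoxy-5-(phenylsulfonyl)-3-(propan-2-yl)furan-2(5H)-one (racemic)
Conditions: mCPBA (2.3 equiv), CH2Cl2, 0 → 25 °C
Reagents that add atoms: 3-chloroperoxybenzoic acid, OOC(=O)c1cccc(Cl)c1
Why: Peracid oxidation of the sulfide to the sulfone by way of the sulfoxide, with the push–pull C3=C4 bond too electron-poor to be epoxidised.

Step 15
Reactants: 14 methyl 3-[(1R,6S)-1-methyl-4-oxo-6-(prop-1-en-2-yl)cyclohex-2-en-1-yl]propanoate; 19 4-methoxy-5-(phenylsulfonyl)-3-(propan-2-yl)furan-2(5H)-one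
Product: 22 methyl 3-[(1S,2S)-5,8-dihydroxy-7-methoxy-1-methyl-4-oxo-6-(propan-2-yl)-2-(prop-1-en-2-yl)-1,2,3,4-tetrahydronaphthalen-1-yl]propanoate, via Michael adduct 20 (not isolated), via diketone tautomer 21 (not isolated)
Conditions: 19 (1.2 equiv), LiOtBu (3 equiv), THF, −78 °C; then 14, −78 → 25 °C; degassed aq. NH4Cl, argon
Reagents that add atoms: none
Why: Proposed new method: the sulfone-stabilised 2-furanolate of 19 should add through C5 to C9 of the enone (vinylogous Michael addition), the C8 enolate so formed should acylate the lactone carbonyl intramolecularly to close six-membered ring C, the released alkoxide on the sulfonyl carbon should expel benzenesulfinate irreversibly, and the resulting ene-dione 21 should tautomerise to the hydroquinone, with no stereocentre formed or touched; the closest known reaction type is the Hauser–Kraus annulation of 3-(phenylsulfonyl)phthalides with cyclohex-2-enones, including 4,4-disubstituted ones, and the new element is a monocyclic tetronate in place of the phthalide.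

Step 16
Reactants: 22 methyl 3-[(1S,2S)-5,8-dihydroxy-7-methoxy-1-methyl-4-oxo-6-(propan-2-yl)-2-(prop-1-en-2-yl)-1,2,3,4-tetrahydronaphthalen-1-yl]propanoate
Product: 23 3-[(1S,2S)-5,8-dihydroxy-7-methoxy-1-methyl-4-oxo-6-(propan-2-yl)-2-(prop-1-en-2-yl)-1,2,3,4-tetrahydronaphthalen-1-yl]propanoic acid (CNP0249049.1)
Conditions: LiOH·H2O (5 equiv), degassed THF/H2O 3:1, argon, 0 → 25 °C; then 1 M HCl to pH 3 at 0 °C, Na2S2O4 wash
Reagents that add atoms: lithium hydroxide, [Li+].[OH-]
Why: Saponification of the unhindered methyl ester, in which the phenoxides are inert to hydroxide, no stereocentre is acidic, the isopropenyl group tolerates brief cold acidification, and exclusion of air with a dithionite wash protects the hydroquinone.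

Compound list
1 | dimethyl mesaconate | COC(=O)/C=C(\C)C(=O)OC | starting material
2 | Danishefsky's diene, (E)-1-methoxy-3-(trimethylsilyloxy)buta-1,3-diene | CO/C=C/C(=C)O[Si](C)(C)C | starting material
3 | dimethyl (1S,6R)-2-methoxy-1-methyl-4-(trimethylsilyloxy)cyclohex-3-ene-1,6-dicarboxylate (C2 not assigned) | COC(=O)[C@@H]1CC(O[Si](C)(C)C)=CC(OC)[C@@]1(C)C(=O)OC | intermediate (not isolated)
4 | dimethyl (1S,6R)-2-methoxy-1-methyl-4-oxocyclohexane-1,6-dicarboxylate (C2 not assigned) | COC(=O)[C@@H]1CC(=O)CC(OC)[C@@]1(C)C(=O)OC | intermediate (not isolated)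
5 | dimethyl (1R,6R)-1-methyl-4-oxocyclohex-2-ene-1,6-dicarboxylate | COC(=O)[C@@H]1CC(=O)C=C[C@@]1(C)C(=O)OC | intermediate
6 | dimethyl (8R,9R)-8-methyl-1,4-dioxaspiro[4.5]dec-6-ene-8,9-dicarboxylate | COC(=O)[C@@H]1CC2(OCCO2)C=C[C@@]1(C)C(=O)OC | intermediate
7 | methyl (8R,9R)-9-[methoxy(methyl)carbamoyl]-8-methyl-1,4-dioxaspiro[4.5]dec-6-ene-8-carboxylate | CON(C)C(=O)[C@@H]1CC2(OCCO2)C=C[C@@]1(C)C(=O)OC | intermediate
8 | methyl (8R,9R)-9-acetyl-8-methyl-1,4-dioxaspiro[4.5]dec-6-ene-8-carboxylate | CC(=O)[C@@H]1CC2(OCCO2)C=C[C@@]1(C)C(=O)OC | intermediate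
9 | methyl (8R,9S)-8-methyl-9-(prop-1-en-2-yl)-1,4-dioxaspiro[4.5]dec-6-ene-8-carboxylate | C=C(C)[C@@H]1CC2(OCCO2)C=C[C@@]1(C)C(=O)OC | intermediate
10 | [(8R,9S)-8-methyl-9-(prop-1-en-2-yl)-1,4-dioxaspiro[4.5]dec-6-en-8-yl]methanol | C=C(C)[C@@H]1CC2(OCCO2)C=C[C@@]1(C)CO | intermediate
11 | (8R,9S)-8-methyl-9-(prop-1-en-2-yl)-1,4-dioxaspiro[4.5]dec-6-ene-8-carbaldehyde | C=C(C)[C@@H]1CC2(OCCO2)C=C[C@@]1(C)C=O | intermediate
12 | methyl (2E)-3-[(8S,9S)-8-methyl-9-(prop-1-en-2-yl)-1,4-dioxaspiro[4.5]dec-6-en-8-yl]prop-2-enoate | C=C(C)[C@@H]1CC2(OCCO2)C=C[C@@]1(C)/C=C/C(=O)OC | intermediate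
13 | methyl 3-[(8R,9S)-8-methyl-9-(prop-1-en-2-yl)-1,4-dioxaspiro[4.5]dec-6-en-8-yl]propanoate | C=C(C)[C@@H]1CC2(OCCO2)C=C[C@@]1(C)CCC(=O)OC | intermediate
14 | methyl 3-[(1R,6S)-1-methyl-4-oxo-6-(prop-1-en-2-yl)cyclohex-2-en-1-yl]propanoate | C=C(C)[C@@H]1CC(=O)C=C[C@@]1(C)CCC(=O)OC | intermediate
15 | 4-methoxyfuran-2(5H)-one | COC1=CC(=O)OC1 | starting material
16 | 3-bromo-4-methoxyfuran-2(5H)-one | COC1=C(Br)C(=O)OC1 | intermediate
17 | 4-methoxy-3-(propan-2-yl)furan-2(5H)-one | COC1=C(C(C)C)C(=O)OC1 | intermediate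
18 | 4-methoxy-5-(phenylsulfanyl)-3-(propan-2-yl)furan-2(5H)-one (racemic) | COC1=C(C(C)C)C(=O)OC1Sc2ccccc2 | intermediate
19 | 4-methoxy-5-(phenylsulfonyl)-3-(propan-2-yl)furan-2(5H)-one (racemic) | COC1=C(C(C)C)C(=O)OC1S(=O)(=O)c2ccccc2 | intermediate
20 | Michael adduct: methyl 3-{1-methyl-2-[3-methoxy-5-oxo-2-(phenylsulfonyl)-4-(propan-2-yl)-2,5-dihydrofuran-2-yl]-4-oxo-6-(prop-1-en-2-yl)cyclohexyl}propanoate (C5 and C10 as in 14; the two new centres not assigned) | C=C(C)[C@@H]1CC(=O)CC(C2(OC(=O)C(C(C)C)=C2OC)S(=O)(=O)c3ccccc3)[C@@]1(C)CCC(=O)OC | intermediate (not isolated)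
21 | diketone tautomer of 22: methyl 3-[7-methoxy-1-methyl-4,5,8-trioxo-6-(propan-2-yl)-2-(prop-1-en-2-yl)-1,2,3,4,4a,5,8,8a-octahydronaphthalen-1-yl]propanoate (C5 and C10 as in 14; C8 and C9 not assigned) | C=C(C)[C@@H]1CC(=O)C2C(=O)C(C(C)C)=C(OC)C(=O)C2[C@@]1(C)CCC(=O)OC | intermediate (not isolated)
22 | methyl 3-[(1S,2S)-5,8-dihydroxy-7-methoxy-1-methyl-4-oxo-6-(propan-2-yl)-2-(prop-1-en-2-yl)-1,2,3,4-tetrahydronaphthalen-1-yl]propanoate | C=C(C)[C@@H]1CC(=O)c2c(O)c(C(C)C)c(OC)c(O)c2[C@@]1(C)CCC(=O)OC | intermediate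
23 | 3-[(1S,2S)-5,8-dihydroxy-7-methoxy-1-methyl-4-oxo-6-(propan-2-yl)-2-(prop-1-en-2-yl)-1,2,3,4-tetrahydronaphthalen-1-yl]propanoic acid | C=C(C)[C@@H]1CC(=O)c2c(O)c(C(C)C)c(OC)c(O)c2[C@@]1(C)CCC(=O)O | target

Total step count: 16. Longest linear sequence: 12 steps (steps 1 to 10, 15 and 16); the donor branch (steps 11 to 14) is four steps from 15.

Steps most likely to fail

Step 15 (labelled step). The tetronate anion may add reversibly and too slowly to C9, which lies next to the quaternary C10. The C8 enolate may also fail to acylate the deactivated vinylogous-carbonate lactone before the adduct reverts or is diverted to the side-chain ester. The fallback uses known reaction types and sets out from 17 and 14. Silylation of 17 (TBSOTf, Et3N) would give tert-butyl{[4-methoxy-3-(propan-2-yl)furan-2-yl]oxy}dimethylsilane F1. Its vinylogous Mukaiyama–Michael addition to 14 (TBSOTf cat., CH2Cl2, −78 °C) would give the silyl enol ether adduct F2 and, after hydrolytic work-up, the keto butenolide F3. KOtBu in THF would then close ring C by intramolecular Claisen acylation of the C8 enolate on the lactone carbonyl, giving the hydroxy ene-dione F4. Dess–Martin oxidation of its C11 carbinol would give 21, which tautomerises to 22, where the route is rejoined.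

Step 1. The strong Lewis acid may desilylate or oligomerise diene 2. The cycloaddition may also become stepwise (conjugate addition, then ring closure), which would loosen the trans relation of the two esters, or the face selectivity may be insufficient. The fallback sets out from 1 and moves the stereocontrol to an auxiliary on the diene, with no Lewis acid. Condensation of (E)-4-methoxybut-3-en-2-one with (2R,5R)-2,5-diphenylpyrrolidine would give (3E)-4-[(2R,5R)-2,5-diphenylpyrrolidin-1-yl]but-3-en-2-one F5. KN(SiMe3)2 and TBSCl would convert it into the chiral 1-amino-3-silyloxy diene (2R,5R)-1-[(1E)-3-(tert-butyldimethylsilyloxy)buta-1,3-dien-1-yl]-2,5-diphenylpyrrolidine F6. Its thermal, concerted cycloaddition with 1 (toluene, 20 to 60 °C) should give the amino cycloadduct F7 with the same regiochemistry and with the E geometry transferred. Dilute HCl in THF would then hydrolyse the silyl enol ether and eliminate the recoverable amine to give 5, where the route is rejoined. The antipodal pyrrolidine would be used if the sense of induction requires it.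

Step 3. Amide exchange at the C4 ester, which sits on a carbon next to the quaternary C10, may be too slow. Forcing it may bring attack on the C1 ester or enolisation at C5. The fallback sets out from 6 and differentiates the esters by hydrolysis instead. LiOH (1.2 equiv, THF/H2O, 0 °C) should cleave only the less hindered C4 ester to give the mono-acid (8R,9R)-8-(methoxycarbonyl)-8-methyl-1,4-dioxaspiro[4.5]dec-6-ene-9-carboxylic acid F8. Activation with 1,1′-carbonyldiimidazole and coupling with N,O-dimethylhydroxylamine hydrochloride would give 7, where the route is rejoined.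

Further compounds
F1 | step 15 | tert-butyl{[4-methoxy-3-(propan-2-yl)furan-2-yl]oxy}dimethylsilane | COc1coc(O[Si](C)(C)C(C)(C)C)c1C(C)C
F2 | step 15 | silyl enol ether adduct: methyl 3-{4-(tert-butyldimethylsilyloxy)-2-[3-methoxy-5-oxo-4-(propan-2-yl)-2,5-dihydrofuran-2-yl]-1-methyl-6-(prop-1-en-2-yl)cyclohex-3-en-1-yl}propanoate (C5 and C10 as in 14; new centres not assigned) | C=C(C)[C@@H]1CC(O[Si](C)(C)C(C)(C)C)=CC(C2OC(=O)C(C(C)C)=C2OC)[C@@]1(C)CCC(=O)OC
F3 | step 15 | keto butenolide: methyl 3-{2-[3-methoxy-5-oxo-4-(propan-2-yl)-2,5-dihydrofuran-2-yl]-1-methyl-4-oxo-6-(prop-1-en-2-yl)cyclohexyl}propanoate (C5 and C10 as in 14; new centres not assigned) | C=C(C)[C@@H]1CC(=O)CC(C2OC(=O)C(C(C)C)=C2OC)[C@@]1(C)CCC(=O)OC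
F4 | step 15 | hydroxy ene-dione: methyl 3-[8-hydroxy-7-methoxy-1-methyl-4,5-dioxo-6-(propan-2-yl)-2-(prop-1-en-2-yl)-1,2,3,4,4a,5,8,8a-octahydronaphthalen-1-yl]propanoate (C5 and C10 as in 14; new centres not assigned) | C=C(C)[C@@H]1CC(=O)C2C(=O)C(C(C)C)=C(OC)C(O)C2[C@@]1(C)CCC(=O)OC
F5 | step 1 | (3E)-4-[(2R,5R)-2,5-diphenylpyrrolidin-1-yl]but-3-en-2-one | CC(=O)/C=C/N1[C@@H](c2ccccc2)CC[C@@H]1c3ccccc3
F6 | step 1 | (2R,5R)-1-[(1E)-3-(tert-butyldimethylsilyloxy)buta-1,3-dien-1-yl]-2,5-diphenylpyrrolidine | C=C(O[Si](C)(C)C(C)(C)C)/C=C/N1[C@@H](c2ccccc2)CC[C@@H]1c3ccccc3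
F7 | step 1 | dimethyl (1S,6R)-4-(tert-butyldimethylsilyloxy)-2-[(2R,5R)-2,5-diphenylpyrrolidin-1-yl]-1-methylcyclohex-3-ene-1,6-dicarboxylate (C2 not assigned) | COC(=O)[C@@H]1CC(O[Si](C)(C)C(C)(C)C)=CC(N2[C@@H](c3ccccc3)CC[C@@H]2c4ccccc4)[C@@]1(C)C(=O)OC
F8 | step 3 | (8R,9R)-8-(methoxycarbonyl)-8-methyl-1,4-dioxaspiro[4.5]dec-6-ene-9-carboxylic acid | OC(=O)[C@@H]1CC2(OCCO2)C=C[C@@]1(C)C(=O)OC
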